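**Retrosynthetic overview**

1. Feature: in the ring carrying the sulfated chain (C1 chain, C2 H, C3 OH, C4 OH, C5 Br, C6 CH2Ar) the C3 hydroxyl is para to C6 and the chain oxygen can bridge to the benzylic carbon. That ring is therefore the benzene ring of a 1-arylisochroman, made from a furan (ring O → C3–OH, C–Br → C5, C–OMe → C4, tether carbon → C6) and a two-carbon alkyne (C1, C2).
2. Endgame: sulfate ⇐ primary alcohol with all phenols silylated; catechols ⇐ methyl ethers; ArCH2Ar′ and the hydroxyethyl chain ⇐ reductive cleavage of the isochroman C1–O bond.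
3. Key disconnection: the benzene and dihydropyran rings of the isochromanol ⇐ intramolecular furan–alkyne [4+2] of a furfuryl homopropargyl ether, the oxygen bridge opening to the C3 phenol.
4. Precursor: ether C–O bond (furyl aryl carbinol + but-3-yn-1-ol) and furyl–CH bond (2-lithio-3-bromo-4-methoxyfuran + 2,3-dibromo-4,5-dimethoxybenzaldehyde).
5. Ring order: furan and aryl ring are bought; the dihydropyran and the new benzene ring form together in the key step; the pyran ring is opened again one step later.

Key step: step 6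

Remark: the target has no stereocentre, so no enantiomer has to be chosen; the benzylic centre of 7–11 is carried racemic and is erased in step 7. The target is taken as the free hydrogen sulfate, as drawn.

**Route**

Step 1
Reactants: 1 5-bromovanillin
Product: 2 2,3-dibromo-4-hydroxy-5-methoxybenzaldehyde
Conditions: Br2 (1.2 equiv), Fe powder (cat.), NaOAc, AcOH, rt
Reagents that add atoms: bromine, BrBr
Why: Electrophilic aromatic bromination should take place at the free position para to the methoxy group, beside the existing bromine, which is the most activated site of the ring.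

Step 2
Reactants: 2 2,3-dibromo-4-hydroxy-5-methoxybenzaldehyde
Product: 3 2,3-dibromo-4,5-dimethoxybenzaldehyde
Conditions: MeI, K2CO3, DMF, rt
Reagents that add atoms: iodomethane, CI
Why: Williamson O-methylation of the acidic, para-formyl phenoxide by SN2 on iodomethane.

Step 3
Reactants: 4 3,4-dibromofuran
Product: 5 3-bromo-4-methoxyfuran
Conditions: NaOMe (1.1 equiv, 25% in MeOH), CuBr (10 mol%), NMP, 90 °C, sealed
Reagents that add atoms: sodium methoxide, C[O-].[Na+]
Why: Copper-catalysed Ullmann-type C–O coupling of a β-bromo five-membered heteroarene with methoxide; the first methoxy group makes the ring more electron-rich, so the second exchange should be slower and one equivalent should stop at the mono-ether.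

Step 4
Reactants: 5 3-bromo-4-methoxyfuran; 3 2,3-dibromo-4,5-dimethoxybenzaldehyde
Product: 7 (3-bromo-4-methoxyfuran-2-yl)(2,3-dibromo-4,5-dimethoxyphenyl)methanol (racemic), via furyllithium 6 (not isolated)
Conditions: LDA (1.0 equiv), THF, −78 °C; then 3 (0.9 equiv), THF, −78 °C; H2O
Reagents that add atoms: none
Why: Deprotonation by the amide base at the furan α-position beside bromine (bromine acidifies the neighbouring C–H more than methoxy does toward a non-coordinating base, as in 3-bromofuran) and 1,2-addition of the furyllithium to the aldehyde; the carbinol centre forms racemic, which is acceptable because it is removed in step 7.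

Step 5
Reactants: 7 (3-bromo-4-methoxyfuran-2-yl)(2,3-dibromo-4,5-dimethoxyphenyl)methanol (racemic); 8 but-3-yn-1-ol
Product: 9 3-bromo-2-[(but-3-yn-1-yloxy)(2,3-dibromo-4,5-dimethoxyphenyl)methyl]-4-methoxyfuran (racemic)
Conditions: 8 (5 equiv), CSA (10 mol%), 4 Å MS, CH2Cl2, −20 → 0 °C
Reagents that add atoms: none
Why: Acid-catalysed SN1 etherification through the furyl- and aryl-stabilised carbocation, trapped by excess primary alcohol, with sieves removing water to protect the methoxyfuran enol ether from hydrolysis and ring opening.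

Step 6
Reactants: 9 3-bromo-2-[(but-3-yn-1-yloxy)(2,3-dibromo-4,5-dimethoxyphenyl)methyl]-4-methoxyfuran (racemic)
Product: 11 8-bromo-1-(2,3-dibromo-4,5-dimethoxyphenyl)-7-methoxyisochroman-6-ol (racemic), via oxanorbornadiene cycloadduct 10 (not isolated)
Conditions: degassed 1,2-dichlorobenzene (0.01 M), BHT (10 mol%), 180–200 °C, sealed tube (microwave)
Reagents that add atoms: none
Why: Proposed new method: on heating, the electron-rich furan (diene termini C2 and C5) and the tethered terminal alkyne should undergo a concerted suprafacial intramolecular [4+2] cycloaddition to oxanorbornadiene 10, forming the bonds furan C2–internal alkyne carbon and furan C5–terminal alkyne carbon; 10 should then open by heterolysis of the C–O bond at the fully substituted bridgehead (the cyclohexadienyl cation is stabilised by the vinylogous methoxy group) and lose the proton of the other bridgehead, so that the furan oxygen becomes the C6 phenol irreversibly. The closest known reaction type is the thermal intramolecular Diels–Alder reaction of furans with tethered alkynes followed by aromatising opening of the oxabicycle to a phenol, known for three-atom tethers and for activated alkynes or aminofurans; the extension is to a four-atom ether tether, an unactivated terminal alkyne and a 2,3,4-trisubstituted furan. The dihydropyran ring closes through the tether as the six-membered ring fused to the new carbocycle (bond from furan C2 to the internal alkyne carbon, the terminal alkyne carbon lying outside that ring), and the carbocycle closes by the two σ-bonds of the cycloaddition and becomes the benzene ring when the bridge opens. No stereocentre is set in the isolated product, since the bridgehead centres of 10 are lost on aromatisation and the existing benzylic centre stays racemic. The step needs regiocontrol of the cycloaddition, which the tether secures because only the internal alkyne carbon can reach furan C2, and a single direction of bridge opening, which the proton-free quaternary bridgehead and the methoxy group secure, placing the hydroxyl para to the benzylic carbon. The bromine at furan C3 and the aryl group on the tether carbon should raise the population of the reactive conformer, and the irreversible aromatisation should pull the cycloaddition forward.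

Step 7
Reactants: 11 8-bromo-1-(2,3-dibromo-4,5-dimethoxyphenyl)-7-methoxyisochroman-6-ol (racemic)
Product: 12 3-bromo-4-(2,3-dibromo-4,5-dimethoxybenzyl)-5-(2-hydroxyethyl)-2-methoxyphenol
Conditions: Et3SiH (5 equiv), TFA/CH2Cl2 (1:4), 0 °C → rt; then K2CO3, MeOH (work-up)
Reagents that add atoms: none
Why: Ionic hydrogenation: acid ionises the doubly benzylic C1–O bond (cation stabilised by the para-hydroxyl of the new ring and the para-methoxy of the aryl group) and triethylsilane delivers hydride irreversibly, giving the diarylmethane, freeing the hydroxyethyl chain and removing the only stereocentre.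

Step 8
Reactants: 12 3-bromo-4-(2,3-dibromo-4,5-dimethoxybenzyl)-5-(2-hydroxyethyl)-2-methoxyphenol
Product: 13 2-[5-acetoxy-3-bromo-2-(2,3-dibromo-4,5-dimethoxybenzyl)-4-methoxyphenyl]ethyl acetate
Conditions: Ac2O, pyridine, DMAP (cat.), CH2Cl2, rt
Reagents that add atoms: acetic anhydride, CC(=O)OC(C)=O
Why: DMAP-catalysed acylation of alcohol and phenol, so that the 2-arylethyl oxygen is an ester and not a borate during the BBr3 step, where bromide could otherwise displace it with aryl participation.

Step 9
Reactants: 13 2-[5-acetoxy-3-bromo-2-(2,3-dibromo-4,5-dimethoxybenzyl)-4-methoxyphenyl]ethyl acetate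
Product: 15 3-bromo-4-(2,3-dibromo-4,5-dihydroxybenzyl)-5-(2-hydroxyethyl)benzene-1,2-diol, via tris-demethylated diacetate 14 (not isolated)
Conditions: BBr3 (8 equiv), CH2Cl2, −78 → 0 °C; then MeOH, 0 → 40 °C
Reagents that add atoms: none
Why: Lewis-acid cleavage of the three aryl methyl ethers by BBr3 (bromide SN2 at O-methyl) at low temperature, followed by methanolysis of both acetates, catalysed by the HBr formed in the methanol quench.

Step 10
Reactants: 15 3-bromo-4-(2,3-dibromo-4,5-dihydroxybenzyl)-5-(2-hydroxyethyl)benzene-1,2-diol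
Product: 16 penta-O-TBS ether of 15
Conditions: TBSCl (10 equiv), imidazole (20 equiv), DMAP (cat.), DMF, 50 °C
Reagents that add atoms: tert-butyldimethylsilyl chloride, CC(C)(C)[Si](C)(C)Cl
Why: Imidazole-promoted silylation of all five hydroxyls, with excess reagent and warming to cover the bromine-flanked phenols.

Step 11
Reactants: 16 penta-O-TBS ether of 15
Product: 17 2-{3-bromo-2-[2,3-dibromo-4,5-bis(tert-butyldimethylsilyloxy)benzyl]-4,5-bis(tert-butyldimethylsilyloxy)phenyl}ethanol
Conditions: CSA (0.2 equiv), MeOH/CH2Cl2 (1:1), 0 °C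
Reagents that add atoms: none
Why: Acid-catalysed methanolysis cleaves a primary alkyl TBS ether much faster than aryl TBS ethers, which are acid-stable, so only the primary alcohol should be unveiled.

Step 12
Reactants: 17 2-{3-bromo-2-[2,3-dibromo-4,5-bis(tert-butyldimethylsilyloxy)benzyl]-4,5-bis(tert-butyldimethylsilyloxy)phenyl}ethanol
Product: 19 2-[3-bromo-2-(2,3-dibromo-4,5-dihydroxybenzyl)-4,5-dihydroxyphenyl]ethyl hydrogen sulfate (CNP0136879.0), via pyridinium tetrasilyl sulfate 18 (not isolated)
Conditions: SO3·pyridine (3 equiv), DMF, rt; then KHF2 (10 equiv), MeOH, rt; Dowex 50WX8 (H+ form), H2O/MeOH, 0 °C; lyophilise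
Reagents that add atoms: sulfur trioxide–pyridine complex, O=S(=O)([O-])[n+]1ccccc1
Why: O-sulfation of the only free hydroxyl by the SO3–amine complex, then bifluoride cleavage of the aryl silyl ethers under mildly acidic conditions that leave the sulfate monoester intact and protect the catechols from oxidation, and cation exchange to the hydrogen sulfate.

**Compound list**

1 | 5-bromovanillin (3-bromo-4-hydroxy-5-methoxybenzaldehyde) | COc1cc(C=O)cc(Br)c1O | starting material
2 | 2,3-dibromo-4-hydroxy-5-methoxybenzaldehyde | COc1cc(C=O)c(Br)c(Br)c1O | intermediate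
3 | 2,3-dibromo-4,5-dimethoxybenzaldehyde | COc1cc(C=O)c(Br)c(Br)c1OC | intermediate
4 | 3,4-dibromofuran | Brc1cocc1Br | starting material
5 | 3-bromo-4-methoxyfuran | COc1cocc1Br | intermediate
6 | (3-bromo-4-methoxyfuran-2-yl)lithium | [Li]c1occ(OC)c1Br | intermediate (not isolated)
7 | (3-bromo-4-methoxyfuran-2-yl)(2,3-dibromo-4,5-dimethoxyphenyl)methanol, racemic | COc1coc(C(O)c2cc(OC)c(OC)c(Br)c2Br)c1Br | intermediate
8 | but-3-yn-1-ol | C#CCCO | starting material
9 | 3-bromo-2-[(but-3-yn-1-yloxy)(2,3-dibromo-4,5-dimethoxyphenyl)methyl]-4-methoxyfuran, racemic | COc1coc(C(OCCC#C)c2cc(OC)c(OC)c(Br)c2Br)c1Br | intermediate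
10 | 8-bromo-1-(2,3-dibromo-4,5-dimethoxyphenyl)-7-methoxy-3,4,6,8a-tetrahydro-1H-6,8a-epoxyisochromene, racemic, either relative configuration at C1 | COC1=C(Br)C23OC1C=C2CCOC3c1cc(OC)c(OC)c(Br)c1Br | intermediate (not isolated)
11 | 8-bromo-1-(2,3-dibromo-4,5-dimethoxyphenyl)-7-methoxyisochroman-6-ol, racemic | COc1c(O)cc2CCOC(c3cc(OC)c(OC)c(Br)c3Br)c2c1Br | intermediate
12 | 3-bromo-4-(2,3-dibromo-4,5-dimethoxybenzyl)-5-(2-hydroxyethyl)-2-methoxyphenol | OCCc1cc(O)c(OC)c(Br)c1Cc1cc(OC)c(OC)c(Br)c1Br | intermediate
13 | 2-[5-acetoxy-3-bromo-2-(2,3-dibromo-4,5-dimethoxybenzyl)-4-methoxyphenyl]ethyl acetate | CC(=O)OCCc1cc(OC(C)=O)c(OC)c(Br)c1Cc1cc(OC)c(OC)c(Br)c1Br | intermediate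
14 | 2-[5-acetoxy-3-bromo-2-(2,3-dibromo-4,5-dihydroxybenzyl)-4-hydroxyphenyl]ethyl acetate | CC(=O)OCCc1cc(OC(C)=O)c(O)c(Br)c1Cc1cc(O)c(O)c(Br)c1Br | intermediate (not isolated)
15 | 3-bromo-4-(2,3-dibromo-4,5-dihydroxybenzyl)-5-(2-hydroxyethyl)benzene-1,2-diol | OCCc1cc(O)c(O)c(Br)c1Cc1cc(O)c(O)c(Br)c1Br | intermediate
16 | penta-O-TBS ether of 15 | CC(C)(C)[Si](C)(C)OCCc1cc(O[Si](C)(C)C(C)(C)C)c(O[Si](C)(C)C(C)(C)C)c(Br)c1Cc1cc(O[Si](C)(C)C(C)(C)C)c(O[Si](C)(C)C(C)(C)C)c(Br)c1Br | intermediate
17 | 2-{3-bromo-2-[2,3-dibromo-4,5-bis(tert-butyldimethylsilyloxy)benzyl]-4,5-bis(tert-butyldimethylsilyloxy)phenyl}ethanol | OCCc1cc(O[Si](C)(C)C(C)(C)C)c(O[Si](C)(C)C(C)(C)C)c(Br)c1Cc1cc(O[Si](C)(C)C(C)(C)C)c(O[Si](C)(C)C(C)(C)C)c(Br)c1Br | intermediate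
18 | pyridinium 2-{3-bromo-2-[2,3-dibromo-4,5-bis(tert-butyldimethylsilyloxy)benzyl]-4,5-bis(tert-butyldimethylsilyloxy)phenyl}ethyl sulfate | [O-]S(=O)(=O)OCCc1cc(O[Si](C)(C)C(C)(C)C)c(O[Si](C)(C)C(C)(C)C)c(Br)c1Cc1cc(O[Si](C)(C)C(C)(C)C)c(O[Si](C)(C)C(C)(C)C)c(Br)c1Br.c1cc[nH+]cc1 | intermediate (not isolated)
19 | 2-[3-bromo-2-(2,3-dibromo-4,5-dihydroxybenzyl)-4,5-dihydroxyphenyl]ethyl hydrogen sulfate (CNP0136879.0) | O=S(=O)(O)OCCc1cc(O)c(O)c(Br)c1Cc1cc(O)c(O)c(Br)c1Br | target

**Step count**

Total: 12 steps. Longest linear sequence: 11 steps (from 5-bromovanillin: steps 1, 2, 4–12).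

**Steps most likely to fail**

1. Step 6 (proposed new method). The cycloaddition may have too high a barrier with a six-membered tether and an unactivated alkyne, so that ionisation of the furfuryl ether or decomposition of the methoxyfuran wins at the temperature needed. The fallback uses known Friedel–Crafts chemistry, sets out from 1 and 3 and rejoins the route at 15. NaBH4 reduction of 3 would give (2,3-dibromo-4,5-dimethoxyphenyl)methanol F1. O-Methylation of 1 (MeI, K2CO3) would give 3-bromo-4,5-dimethoxybenzaldehyde F2. Wittig methylenation would give 1-bromo-5-ethenyl-2,3-dimethoxybenzene F3. Hydroboration–oxidation (9-BBN; NaBO3) would give 2-(3-bromo-4,5-dimethoxyphenyl)ethanol F4, and acetylation 2-(3-bromo-4,5-dimethoxyphenyl)ethyl acetate F5. AlCl3-mediated benzylation of F5 with F1 (CH2Cl2, 0 °C) is expected para to the unhindered methoxy group, between chain and bromine, and would give 2-[3-bromo-2-(2,3-dibromo-4,5-dimethoxybenzyl)-4,5-dimethoxyphenyl]ethyl acetate F6. BBr3 followed by methanol, as in step 9, would then give 15.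

2. Step 5. Acid may hydrolyse or ring-open the methoxyfuran (enol ether hydrolysis, Piancatelli-type opening) faster than the carbocation is trapped by the alcohol. The fallback builds the alkyne after a base-mediated O-alkylation, sets out from 7 and rejoins at 9. NaH and allyl bromide (THF, 0 °C) would give 2-[(allyloxy)(2,3-dibromo-4,5-dimethoxyphenyl)methyl]-3-bromo-4-methoxyfuran F7. 9-BBN then NaBO3 would give 3-[(3-bromo-4-methoxyfuran-2-yl)(2,3-dibromo-4,5-dimethoxyphenyl)methoxy]propan-1-ol F8. Dess–Martin oxidation would give 3-[(3-bromo-4-methoxyfuran-2-yl)(2,3-dibromo-4,5-dimethoxyphenyl)methoxy]propanal F9. Ohira–Bestmann homologation (dimethyl (1-diazo-2-oxopropyl)phosphonate, K2CO3, MeOH) would then give 9.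

3. Step 4. The amide base may remove the α-proton beside the methoxy group instead of the one beside bromine, which would place the tether on the wrong furan carbon. The fallback blocks that position, sets out from 5 and rejoins at 7. LDA with in situ TMSCl (THF, −78 °C) would give (4-bromo-3-methoxyfuran-2-yl)trimethylsilane F10. A second deprotonation with LDA at the only remaining α-position, beside bromine, and addition to 3 would give [3-bromo-4-methoxy-5-(trimethylsilyl)furan-2-yl](2,3-dibromo-4,5-dimethoxyphenyl)methanol F11. TBAF (THF, rt) would remove the furyl silyl group and give 7.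

Further compounds
F1 | step 6 | (2,3-dibromo-4,5-dimethoxyphenyl)methanol | COc1cc(CO)c(Br)c(Br)c1OC
F2 | step 6 | 3-bromo-4,5-dimethoxybenzaldehyde | COc1cc(C=O)cc(Br)c1OC
F3 | step 6 | 1-bromo-5-ethenyl-2,3-dimethoxybenzene | COc1cc(C=C)cc(Br)c1OC
F4 | step 6 | 2-(3-bromo-4,5-dimethoxyphenyl)ethanol | COc1cc(CCO)cc(Br)c1OC
F5 | step 6 | 2-(3-bromo-4,5-dimethoxyphenyl)ethyl acetate | COc1cc(CCOC(C)=O)cc(Br)c1OC
F6 | step 6 | 2-[3-bromo-2-(2,3-dibromo-4,5-dimethoxybenzyl)-4,5-dimethoxyphenyl]ethyl acetate | CC(=O)OCCc1cc(OC)c(OC)c(Br)c1Cc1cc(OC)c(OC)c(Br)c1Br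
F7 | step 5 | 2-[(allyloxy)(2,3-dibromo-4,5-dimethoxyphenyl)methyl]-3-bromo-4-methoxyfuran, racemic | COc1coc(C(OCC=C)c2cc(OC)c(OC)c(Br)c2Br)c1Br
F8 | step 5 | 3-[(3-bromo-4-methoxyfuran-2-yl)(2,3-dibromo-4,5-dimethoxyphenyl)methoxy]propan-1-ol, racemic | COc1coc(C(OCCCO)c2cc(OC)c(OC)c(Br)c2Br)c1Br
F9 | step 5 | 3-[(3-bromo-4-methoxyfuran-2-yl)(2,3-dibromo-4,5-dimethoxyphenyl)methoxy]propanal, racemic | COc1coc(C(OCCC=O)c2cc(OC)c(OC)c(Br)c2Br)c1Br
F10 | step 4 | (4-bromo-3-methoxyfuran-2-yl)trimethylsilane | COc1c(Br)coc1[Si](C)(C)C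
F11 | step 4 | [3-bromo-4-methoxy-5-(trimethylsilyl)furan-2-yl](2,3-dibromo-4,5-dimethoxyphenyl)methanol, racemic | COc1c([Si](C)(C)C)oc(C(O)c2cc(OC)c(OC)c(Br)c2Br)c1Br
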